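**Retrosynthetic overview**

1. Kazinol H (12) ⇒ O1–C2 disconnection: enantioselective 6-endo hydroalkoxylation of the (E)-1,3-diarylpropene 11. Ring C is closed last and the only stereocenter is set in this C–O bond-forming step.
2. 11 ⇒ C4–C4a disconnection: dehydrative Friedel–Crafts allylation of the tert-prenyl resorcinol 10 (ring A) with the aryl vinyl carbinol 8 (ring B).
3. 8 ⇒ aldehyde 6 + vinylmagnesium bromide; 6 ⇒ bromochromene aldehyde 4 + prenylBpin (linear-selective coupling); 4 ⇒ 2-bromo-4,5-dihydroxybenzaldehyde + 3-chloro-3-methylbut-1-yne.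
4. 10 ⇒ 4-bromoresorcinol + the same prenylBpin (branched-selective coupling).
5. Ring order: the dimethylpyran ring fused to ring B first (step 1), ring C last (step 6); rings A and B are bought as benzenes.

Assumption: the target SMILES encodes the (2S) flavan, and 2-bromo-4,5-dihydroxybenzaldehyde is taken as a catalogue compound.

**Route**

Step 1
Reactants: 1 2-bromo-4,5-dihydroxybenzaldehyde; 2 3-chloro-3-methylbut-1-yne
Product: 4 5-bromo-8-hydroxy-2,2-dimethyl-2H-chromene-6-carbaldehyde, via propargyl ether 3 (not isolated)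
Conditions: 2 (1.3 equiv), K2CO3 (1.05 equiv), KI (0.2 equiv), NMP, 60 °C; excess 2 stripped in vacuo; then 150 °C, same flask
Reagents that add atoms: 3-chloro-3-methylbut-1-yne (2), C#CC(C)(C)Cl
Why: The more acidic 4-OH (para to CHO) is O-alkylated selectively, and the aryl 1,1-dimethylpropargyl ether then undergoes thermal propargyl Claisen rearrangement, 1,5-H shift and oxa-6π electrocyclisation at the only free ortho carbon to give the 2,2-dimethylchromene; no stereocenter.

Step 2
Reactants: 4 5-bromo-8-hydroxy-2,2-dimethyl-2H-chromene-6-carbaldehyde; 5 prenylboronic acid pinacol ester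
Product: 6 8-hydroxy-2,2-dimethyl-5-(3-methylbut-2-en-1-yl)-2H-chromene-6-carbaldehyde
Conditions: 5 (1.5 equiv), PdCl2(IPent)(3-chloropyridine) (2 mol%) [IPent = 1,3-bis(2,6-di(pentan-3-yl)phenyl)imidazol-2-ylidene], K3PO4 (3 equiv), THF/H2O, 65 °C
Reagents that add atoms: prenylboronic acid pinacol ester (5), CC(C)=CCB1OC(C)(C)C(C)(C)O1
Why: α-Selective allyl–aryl Suzuki–Miyaura coupling; with the very bulky monodentate carbene the allylpalladium equilibrates to its primary terminus before reductive elimination, and the di-ortho-substituted aryl group also disfavors the tertiary terminus, so the linear prenyl group results; no stereocenter.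

Step 3
Reactants: 6 8-hydroxy-2,2-dimethyl-5-(3-methylbut-2-en-1-yl)-2H-chromene-6-carbaldehyde; 7 vinylmagnesium bromide
Product: 8 6-(1-hydroxyprop-2-en-1-yl)-2,2-dimethyl-5-(3-methylbut-2-en-1-yl)-2H-chromen-8-ol (racemic)
Conditions: 7 (2.5 equiv), THF, −78 to 0 °C; sat. NH4Cl
Reagents that add atoms: vinylmagnesium bromide (7), C=C[Mg]Br
Why: Grignard 1,2-addition to the aldehyde after the first equivalent deprotonates the phenol; the carbinol center is left racemic because it is ionised and erased in step 5.

Step 4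
Reactants: 9 4-bromobenzene-1,3-diol; 5 prenylboronic acid pinacol ester
Product: 10 4-(2-methylbut-3-en-2-yl)benzene-1,3-diol
Conditions: 5 (1.5 equiv), Pd(OAc)2 (3 mol%), 1,1'-bis(di-tert-butylphosphino)ferrocene (3.6 mol%), K3PO4 (3 equiv), degassed THF/H2O, 50 °C
Reagents that add atoms: prenylboronic acid pinacol ester (5), CC(C)=CCB1OC(C)(C)C(C)(C)O1
Why: γ-Selective allyl–aryl Suzuki–Miyaura coupling; SE2'-type transmetalation puts palladium on the tertiary carbon and the bulky chelating bisphosphine blocks the π-allyl isomerisation, so reductive elimination gives the 1,1-dimethylallyl (reverse prenyl) arene; no stereocenter.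

Step 5
Reactants: 8 6-(1-hydroxyprop-2-en-1-yl)-2,2-dimethyl-5-(3-methylbut-2-en-1-yl)-2H-chromen-8-ol; 10 4-(2-methylbut-3-en-2-yl)benzene-1,3-diol
Product: 11 4-[(2E)-3-[8-hydroxy-2,2-dimethyl-5-(3-methylbut-2-en-1-yl)-2H-chromen-6-yl]prop-2-en-1-yl]-6-(2-methylbut-3-en-2-yl)benzene-1,3-diol
Conditions: 10 (2.5 equiv, excess recovered), HFIP/CH2Cl2 1:1, 0 °C to rt
Reagents that add atoms: none
Why: Dehydrative Friedel–Crafts allylation (SN1): HFIP ionises the doubly activated carbinol to a p-alkoxy-stabilised 1-arylallyl cation, which C6 of the resorcinol (para to one OH, ortho to the other) captures at the unhindered terminus to give the conjugated E-alkene, while HFIP is too weak an acid to protonate the prenyl, tert-prenyl or chromene C=C bonds.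

Step 6
Reactants: 11 4-[(2E)-3-[8-hydroxy-2,2-dimethyl-5-(3-methylbut-2-en-1-yl)-2H-chromen-6-yl]prop-2-en-1-yl]-6-(2-methylbut-3-en-2-yl)benzene-1,3-diol
Product: 12 kazinol H, (2S)-2-[8-hydroxy-2,2-dimethyl-5-(3-methylbut-2-en-1-yl)-2H-chromen-6-yl]-6-(2-methylbut-3-en-2-yl)-3,4-dihydro-2H-chromen-7-ol
Conditions: confined chiral IDPi Brønsted acid [imidodiphosphorimidate built from two 3,3'-bis[3,5-bis(trifluoromethyl)phenyl]-BINOL units with P=N–SO2CF3 groups; antipode that gives 2S] (5 mol%), 5 Å MS, CHCl3, −30 °C; Et3N quench at full conversion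
Reagents that add atoms: none
Why: Proposed new method: catalytic enantioselective 6-endo Markovnikov hydroalkoxylation of a 2-cinnamylphenol to a flavan. The confined acid hydrogen-bonds the ortho phenol and protonates C3 of the anethole-type alkene; the resulting p-alkoxybenzylic cation is held as a contact ion pair in the chiral pocket and is captured by the bound phenol oxygen on one face, which sets C2 as S (the catalyst antipode is fixed by running both enantiomers once). The directed, near-concerted pathway is open only to this alkene, which should let it outrun undirected protonation of the prenyl, tert-prenyl and chromene olefins at low temperature. The closest known reactions are the confined-acid asymmetric intramolecular hydroalkoxylation of unactivated alkenols and the racemic acid-mediated cyclisation of 2-cinnamylphenols to flavans; closure of a phenol onto a 1,2-disubstituted styrene to a secondary benzylic ether in a polyolefinic substrate is the new part.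

**Compound list**

1 | 2-bromo-4,5-dihydroxybenzaldehyde | O=Cc1cc(O)c(O)cc1Br | starting material
2 | 3-chloro-3-methylbut-1-yne | C#CC(C)(C)Cl | starting material
3 | 2-bromo-5-hydroxy-4-[(2-methylbut-3-yn-2-yl)oxy]benzaldehyde (propargyl ether) | O=Cc1cc(O)c(OC(C)(C)C#C)cc1Br | intermediate
4 | 5-bromo-8-hydroxy-2,2-dimethyl-2H-chromene-6-carbaldehyde | CC1(C)C=Cc2c(Br)c(C=O)cc(O)c2O1 | intermediate
5 | 4,4,5,5-tetramethyl-2-(3-methylbut-2-en-1-yl)-1,3,2-dioxaborolane (prenylboronic acid pinacol ester) | CC(C)=CCB1OC(C)(C)C(C)(C)O1 | starting material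
6 | 8-hydroxy-2,2-dimethyl-5-(3-methylbut-2-en-1-yl)-2H-chromene-6-carbaldehyde | CC(C)=CCc1c(C=O)cc(O)c2OC(C)(C)C=Cc12 | intermediate
7 | vinylmagnesium bromide | C=C[Mg]Br | starting material
8 | 6-(1-hydroxyprop-2-en-1-yl)-2,2-dimethyl-5-(3-methylbut-2-en-1-yl)-2H-chromen-8-ol (racemic) | C=CC(O)c1cc(O)c2OC(C)(C)C=Cc2c1CC=C(C)C | intermediate
9 | 4-bromobenzene-1,3-diol | Oc1ccc(Br)c(O)c1 | starting material
10 | 4-(2-methylbut-3-en-2-yl)benzene-1,3-diol | C=CC(C)(C)c1ccc(O)cc1O | intermediate
11 | 4-[(2E)-3-[8-hydroxy-2,2-dimethyl-5-(3-methylbut-2-en-1-yl)-2H-chromen-6-yl]prop-2-en-1-yl]-6-(2-methylbut-3-en-2-yl)benzene-1,3-diol | C=CC(C)(C)c1cc(C/C=C/c2cc(O)c3OC(C)(C)C=Cc3c2CC=C(C)C)c(O)cc1O | intermediate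
12 | kazinol H, (2S)-2-[8-hydroxy-2,2-dimethyl-5-(3-methylbut-2-en-1-yl)-2H-chromen-6-yl]-6-(2-methylbut-3-en-2-yl)-3,4-dihydro-2H-chromen-7-ol | C=CC(C)(C)c1cc2c(cc1O)O[C@H](c1cc(O)c3c(c1CC=C(C)C)C=CC(C)(C)O3)CC2 | target

**Step count and risk**

Total steps: 6. Longest linear sequence: 5 (steps 1, 2, 3, 5, 6); step 4 is the one-step side branch.

The three steps most likely to fail:

Step 6 (the proposed new method). Risks are acid isomerisation of the prenyl group, low enantioselectivity, and re-ionisation of the product ether. The fallback uses known chemistry, sets out from 8 and 10, and comes back at 12. Oxidise 8 with MnO2 (CH2Cl2, rt) to the aryl vinyl ketone 1-[8-hydroxy-2,2-dimethyl-5-(3-methylbut-2-en-1-yl)-2H-chromen-6-yl]prop-2-en-1-one F1. Add resorcinol 10 to it in a conjugate Friedel–Crafts reaction (HFIP, rt) to give the ketone 3-[2,4-dihydroxy-5-(2-methylbut-3-en-2-yl)phenyl]-1-[8-hydroxy-2,2-dimethyl-5-(3-methylbut-2-en-1-yl)-2H-chromen-6-yl]propan-1-one F2, which is in equilibrium with its cyclic hemiketal. Reduce it by Noyori asymmetric transfer hydrogenation, RuCl[(R,R)-TsDPEN](p-cymene), HCO2H/Et3N, to the carbinol (1R)-3-[2,4-dihydroxy-5-(2-methylbut-3-en-2-yl)phenyl]-1-[8-hydroxy-2,2-dimethyl-5-(3-methylbut-2-en-1-yl)-2H-chromen-6-yl]propan-1-ol F3. Close the same O1–C2 bond by Mitsunobu cyclisation (PPh3, DIAD, THF, 0 °C); this inverts the carbinol center and gives (2S)-12 without any alkene protonation.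

Step 4. The branched-selective coupling has to build an aryl–quaternary carbon next to a free phenoxide on an electron-rich bromide, so low conversion or leakage to the linear isomer is possible. The fallback sets out from 9 and comes back at 10. Palladium-catalysed α-arylation of isobutyraldehyde with 9 (Pd(OAc)2, rac-BINAP, Cs2CO3, dioxane, 80 °C) gives 2-(2,4-dihydroxyphenyl)-2-methylpropanal F4, handled as its ring-closed lactol. Wittig methylenation (Ph3P=CH2 from Ph3PCH3Br/KOtBu, excess, THF) then turns the formyl group into the vinyl group of 10. The quaternary carbon is thus made by enolate arylation and not by allyl transfer.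

Step 5. The cation can be trapped by ring B of a second molecule, by oxygen, or at C2 of the resorcinol, and over-allylation is possible. The fallback sets out from 8 and 10 and comes back at 11. It replaces carbocation chemistry by π-allyl chemistry under neutral conditions: Pd(PPh3)4 (5 mol%), Et3B (activates the allylic OH), THF, 50 °C. Zerovalent palladium ionises 8 to a 1-aryl-π-allyl complex that the resorcinol attacks through carbon at the unsubstituted terminus, giving the same E-alkene; this fallback makes no new compound (F0).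

**Further compounds**

F1 | step 6 | 1-[8-hydroxy-2,2-dimethyl-5-(3-methylbut-2-en-1-yl)-2H-chromen-6-yl]prop-2-en-1-one | C=CC(=O)c1cc(O)c2OC(C)(C)C=Cc2c1CC=C(C)C
F2 | step 6 | 3-[2,4-dihydroxy-5-(2-methylbut-3-en-2-yl)phenyl]-1-[8-hydroxy-2,2-dimethyl-5-(3-methylbut-2-en-1-yl)-2H-chromen-6-yl]propan-1-one | C=CC(C)(C)c1cc(CCC(=O)c2cc(O)c3OC(C)(C)C=Cc3c2CC=C(C)C)c(O)cc1O
F3 | step 6 | (1R)-3-[2,4-dihydroxy-5-(2-methylbut-3-en-2-yl)phenyl]-1-[8-hydroxy-2,2-dimethyl-5-(3-methylbut-2-en-1-yl)-2H-chromen-6-yl]propan-1-ol | C=CC(C)(C)c1cc(CC[C@@H](O)c2cc(O)c3OC(C)(C)C=Cc3c2CC=C(C)C)c(O)cc1O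
F4 | step 4 | 2-(2,4-dihydroxyphenyl)-2-methylpropanal | CC(C)(C=O)c1ccc(O)cc1O
F0 | step 5 | none | none
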